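The target is opened at the saturated A–B bridge (late McMurry closure of a dialdehyde) and, decisively, at ring D, where the C1 oxygen, the C2 biaryl bond to ring A and the C3 ethano bridge to ring C occupy three adjacent carbons. This contiguous pattern maps onto 3-methoxybenzyne: in one flask the phenethyl Grignard reagent carrying rings C and B adds meta to the methoxy group, and the ortho-metallated arene so formed is transmetallated to zinc and cross-coupled with the ring A iodide. The precursors are 3-fluoroanisole, a diaryl ether phenethylmagnesium bromide and an ortho-iodoaryl dioxolane; both future bridge aldehydes stay masked as acetals.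

Key step: step 7

Assumption: the target has no stereocentre and no specified axis, so the macrocycle is made without regard to any axial or helical chirality; the alkene geometry of 18 is immaterial because that bond is hydrogenated.

Step 1
Reactants: 1 tyrosol; 2 3-bromo-4-methoxybenzaldehyde
Product: 3 3-[4-(2-hydroxyethyl)phenoxy]-4-methoxybenzaldehyde
Conditions: CuI (cat.), N,N-dimethylglycine hydrochloride (cat.), Cs2CO3, 1,4-dioxane, 90 °C, N2
Reagents that add atoms: none
Why: Ullmann-type diaryl ether coupling, in which Cs2CO3 deprotonates only the phenol of 1, so the copper phenoxide displaces the aryl bromide while the primary alcohol and the non-enolisable aldehyde are left alone.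

Step 2
Reactants: 3 3-[4-(2-hydroxyethyl)phenoxy]-4-methoxybenzaldehyde
Product: 5 3-[4-(2-bromoethyl)phenoxy]-4-methoxybenzaldehyde, via mesylate 4 (not isolated)
Conditions: MsCl, Et3N, THF, 0 °C; then LiBr, THF, 60 °C
Reagents that add atoms: lithium bromide, [Li+].[Br-]
Why: Sulfonylation of the primary alcohol followed by SN2 displacement with bromide (Finkelstein-type) is neutral towards the aldehyde and the diaryl ether and avoids phosphine/CBr4 reagents that could olefinate the aldehyde.

Step 3
Reactants: 5 3-[4-(2-bromoethyl)phenoxy]-4-methoxybenzaldehyde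
Product: 6 2-{3-[4-(2-bromoethyl)phenoxy]-4-methoxyphenyl}-1,3-dioxolane
Conditions: ethylene glycol, p-TsOH·H2O (cat.), toluene, reflux, Dean–Stark; NaHCO3 work-up
Reagents that add atoms: ethylene glycol, OCCO
Why: Acid-catalysed acetalisation driven by azeotropic removal of water masks the aldehyde as a dioxolane that is inert to organomagnesium reagents, and the primary bromide does not react with the weakly nucleophilic diol under acid.

Step 4
Reactants: 6 2-{3-[4-(2-bromoethyl)phenoxy]-4-methoxyphenyl}-1,3-dioxolane
Product: 7 {2-[4-(5-(1,3-dioxolan-2-yl)-2-methoxyphenoxy)phenyl]ethyl}magnesium bromide (kept as a titrated THF solution)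
Conditions: Mg turnings (activated by a little 1,2-dibromoethane), THF, 25–40 °C, slow addition of 6
Reagents that add atoms: magnesium, [Mg]
Why: Grignard formation by insertion of magnesium into the primary C–Br bond, with the acetal and the aryl ethers as tolerated spectators and slow addition limiting Wurtz dimerisation.

Step 5
Reactants: 8 3-methoxybenzaldehyde
Product: 9 2-iodo-5-methoxybenzaldehyde
Conditions: ICl, AcOH, rt
Reagents that add atoms: iodine monochloride, ClI
Why: Electrophilic aromatic iodination, directed by the methoxy group to its para position (ortho to the formyl group), the site between the two substituents being hindered.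

Step 6
Reactants: 9 2-iodo-5-methoxybenzaldehyde
Product: 10 2-(2-iodo-5-methoxyphenyl)-1,3-dioxolane
Conditions: ethylene glycol, p-TsOH·H2O (cat.), toluene, reflux, Dean–Stark; NaHCO3 work-up
Reagents that add atoms: ethylene glycol, OCCO
Why: Standard acid-catalysed dioxolane formation with removal of water protects the aldehyde against the organometallic species of the next step and leaves the aryl iodide untouched.

Step 7
Reactants: 11 3-fluoroanisole; 7 {2-[4-(5-(1,3-dioxolan-2-yl)-2-methoxyphenoxy)phenyl]ethyl}magnesium bromide; 10 2-(2-iodo-5-methoxyphenyl)-1,3-dioxolane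
Product: 16 2-{2'-[2-(4-{[5-(1,3-dioxolan-2-yl)-2-methoxyphenyl]oxy}phenyl)ethyl]-4,6'-dimethoxybiphenyl-2-yl}-1,3-dioxolane (open A–D–C–B tetraaryl, both aldehydes masked), via aryllithium 12 (not isolated), via 3-methoxybenzyne 13 (not isolated), via arylmagnesium bromide 14 (not isolated), via arylzinc chloride 15 (not isolated)
Conditions: 11 (slight excess), n-BuLi (slight deficit to 11), THF, −78 °C; 7 (limiting) in THF, −78 °C → rt; ZnCl2, THF, rt; then 10, Pd2(dba)3 (cat.), SPhos (cat.), THF, 60 °C
Reagents that add atoms: none
Why: n-BuLi removes the proton of 11 between fluorine and methoxy to give 12, and on warming with 7 present the metal fluoride is expelled to give 3-methoxybenzyne 13. The alkylmagnesium reagent adds across the strained bond with its carbon going to the aryne carbon remote from OMe, the more electrophilic end of the distorted aryne; the new carbanion therefore sits next to oxygen, stabilised inductively and by O–Mg chelation, which fixes the 1,2,3-pattern of ring D in 14. Exchange with ZnCl2 gives arylzinc 15; zerovalent palladium carrying SPhos inserts into the C–I bond of 10, accepts the aryl group from zinc and reductively eliminates the tri-ortho-substituted biaryl (Negishi coupling). The closest known reaction type is the three-component aryne coupling by carbomagnesiation followed by electrophilic capture of the ortho-metallated arene. No ring is closed and no stereocentre is formed; the only selectivity needed is the regiochemistry of addition to the aryne, secured by the methoxy group beside the triple bond, while both dioxolanes are inert to every organometallic present and 7 as limiting reagent leaves no alkylzinc to compete in the coupling.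

Step 8
Reactants: 16 open A–D–C–B tetraaryl bis(dioxolane)
Product: 17 2'-{2-[4-(5-formyl-2-methoxyphenoxy)phenyl]ethyl}-4,6'-dimethoxybiphenyl-2-carbaldehyde
Conditions: 2 M HCl, THF, rt
Reagents that add atoms: water, O
Why: Acid-catalysed acetal hydrolysis releases both aryl aldehydes together, and nothing else in the molecule (aryl ethers, biaryl, saturated bridge) is acid-labile.

Step 9
Reactants: 17 2'-{2-[4-(5-formyl-2-methoxyphenoxy)phenyl]ethyl}-4,6'-dimethoxybiphenyl-2-carbaldehyde
Product: 18 macrocyclic stilbene (16-membered ring; A–B bridge as CH=CH of either geometry; methoxy groups on rings A, B and D)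
Conditions: TiCl4, Zn dust, THF, reflux; 17 added over about 24 h by syringe pump (high dilution)
Reagents that add atoms: none
Why: McMurry reductive coupling of the two aryl aldehydes on low-valent titanium closes the 16-membered ring as the A–B stilbene, with slow addition at high dilution favouring the intramolecular pathway.

Step 10
Reactants: 18 macrocyclic stilbene
Product: 19 trimethyl ether of the target (saturated macrocycle, OMe on rings A, B and D)
Conditions: H2 (1 atm), 10% Pd/C, EtOAc, rt
Reagents that add atoms: none
Why: Heterogeneous catalytic hydrogenation saturates the stilbene double bond of either geometry, and the aryl ethers carry no hydrogenolysable benzylic C–O bond.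

Step 11
Reactants: 19 trimethyl ether of the target
Product: 20 target
Conditions: BBr3, CH2Cl2, −78 °C → rt; then H2O
Reagents that add atoms: none
Why: Lewis-acid cleavage of the three aryl methyl ethers by BBr3 (bromide attack on the O-methyl of the boron-complexed ether) frees the phenols, and the diaryl ether, lacking an sp3 carbon on oxygen, is not cleaved.

Compound list
1 | tyrosol, 4-(2-hydroxyethyl)phenol | OCCc1ccc(O)cc1 | starting material
2 | 3-bromo-4-methoxybenzaldehyde | COc1ccc(C=O)cc1Br | starting material
3 | 3-[4-(2-hydroxyethyl)phenoxy]-4-methoxybenzaldehyde | OCCc1ccc(cc1)Oc1cc(C=O)ccc1OC | intermediate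
4 | 2-[4-(5-formyl-2-methoxyphenoxy)phenyl]ethyl methanesulfonate | CS(=O)(=O)OCCc1ccc(cc1)Oc1cc(C=O)ccc1OC | intermediate
5 | 3-[4-(2-bromoethyl)phenoxy]-4-methoxybenzaldehyde | BrCCc1ccc(cc1)Oc1cc(C=O)ccc1OC | intermediate
6 | 2-{3-[4-(2-bromoethyl)phenoxy]-4-methoxyphenyl}-1,3-dioxolane | BrCCc1ccc(cc1)Oc1cc(ccc1OC)C1OCCO1 | intermediate
7 | {2-[4-(5-(1,3-dioxolan-2-yl)-2-methoxyphenoxy)phenyl]ethyl}magnesium bromide | Br[Mg]CCc1ccc(cc1)Oc1cc(ccc1OC)C1OCCO1 | intermediate
8 | 3-methoxybenzaldehyde | COc1cccc(C=O)c1 | starting material
9 | 2-iodo-5-methoxybenzaldehyde | COc1ccc(I)c(C=O)c1 | intermediate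
10 | 2-(2-iodo-5-methoxyphenyl)-1,3-dioxolane | COc1ccc(I)c(c1)C1OCCO1 | intermediate
11 | 3-fluoroanisole | COc1cccc(F)c1 | starting material
12 | 2-fluoro-6-methoxyphenyllithium | [Li]c1c(F)cccc1OC | intermediate
13 | 3-methoxybenzyne (1,2-didehydro-3-methoxybenzene) | COC1=CC=CC#C1 | intermediate
14 | (2-methoxy-6-{2-[4-(5-(1,3-dioxolan-2-yl)-2-methoxyphenoxy)phenyl]ethyl}phenyl)magnesium bromide | COc1cccc(CCc2ccc(cc2)Oc2cc(ccc2OC)C2OCCO2)c1[Mg]Br | intermediate
15 | (2-methoxy-6-{2-[4-(5-(1,3-dioxolan-2-yl)-2-methoxyphenoxy)phenyl]ethyl}phenyl)zinc chloride | COc1cccc(CCc2ccc(cc2)Oc2cc(ccc2OC)C2OCCO2)c1[Zn]Cl | intermediate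
16 | 2-{2'-[2-(4-{[5-(1,3-dioxolan-2-yl)-2-methoxyphenyl]oxy}phenyl)ethyl]-4,6'-dimethoxybiphenyl-2-yl}-1,3-dioxolane | COc1cccc(CCc2ccc(cc2)Oc2cc(ccc2OC)C2OCCO2)c1-c1ccc(OC)cc1C1OCCO1 | intermediate
17 | 2'-{2-[4-(5-formyl-2-methoxyphenoxy)phenyl]ethyl}-4,6'-dimethoxybiphenyl-2-carbaldehyde | COc1cccc(CCc2ccc(cc2)Oc2cc(C=O)ccc2OC)c1-c1ccc(OC)cc1C=O | intermediate
18 | macrocyclic stilbene, 16-membered, A–B bridge CH=CH (geometry not controlled), tri-O-methyl | COc1ccc2c(c1)C=Cc1ccc(OC)c(c1)Oc1ccc(cc1)CCc1cccc(OC)c1-2 | intermediate
19 | trimethyl ether of the target | COc1ccc2c(c1)CCc1ccc(OC)c(c1)Oc1ccc(cc1)CCc1cccc(OC)c1-2 | intermediate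
20 | target | Oc1ccc2c(c1)CCc1ccc(O)c(c1)Oc1ccc(cc1)CCc1cccc(O)c1-2 | target

Total step count: 11. Longest linear sequence: 9 steps (steps 1, 2, 3, 4, 7, 8, 9, 10, 11).

Steps most likely to fail

1. Step 7. The aryne may be consumed by β-hydride transfer from the phenethylmagnesium reagent (reduction in place of carbometallation) or by self-addition of lithiated 11. The congested arylmetal may also be protonated before the palladium cycle turns over. The fallback avoids the aryne and sets out from 7 and 10, returning at 16.
   - Grignard reagent 7 is joined by Kumada–Corriu coupling (Pd(dppf)Cl2, THF, rt to 40 °C) to purchased 1-bromo-2-chloro-3-methoxybenzene (COc1cccc(Br)c1Cl). Only the C–Br bond should react, giving 2-{3-[4-(2-(2-chloro-3-methoxyphenyl)ethyl)phenoxy]-4-methoxyphenyl}-1,3-dioxolane F1.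
   - Iodide 10 is converted by Miyaura borylation (B2pin2, Pd(dppf)Cl2, KOAc, dioxane, 80 °C) into 2-[2-(1,3-dioxolan-2-yl)-4-methoxyphenyl]-4,4,5,5-tetramethyl-1,3,2-dioxaborolane F2.
   - Suzuki–Miyaura coupling of the flanked chloride F1 with F2 (Pd(OAc)2, SPhos, K3PO4, toluene/water, 100 °C) should then give 16.

2. Step 9. Intermolecular carbonyl coupling to oligomers, or arrest at the titanium pinacolate, may outrun closure of the strained 16-membered ring. The fallback sets out from 17 and returns at 18.
   - Double Wittig methylenation (Ph3PCH3Br, KOt-Bu, THF, 0 °C) gives 2-ethenyl-2'-{2-[4-(5-ethenyl-2-methoxyphenoxy)phenyl]ethyl}-4,6'-dimethoxybiphenyl F3.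
   - Ring-closing metathesis with second-generation Grubbs catalyst (toluene, high dilution, 60–80 °C, ethene purged) should close the same bridge as the stilbene 18. The metathesis is reversible, which lets oligomers funnel back to the ring.

3. Step 1. Slow oxidative addition into the electron-rich ortho-methoxy aryl bromide may allow competing O-arylation of the primary alcohol or base-mediated loss of the aldehyde. The fallback sets out from 1 and returns at 3.
   - Chan–Lam–Evans coupling of tyrosol 1 with purchased (5-formyl-2-methoxyphenyl)boronic acid (COc1ccc(C=O)cc1B(O)O) under Cu(OAc)2, pyridine, 4 Å molecular sieves, CH2Cl2, air, rt arylates the phenol oxidatively at room temperature and should give 3 directly.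

Further compounds
F1 | step 7 | 2-{3-[4-(2-(2-chloro-3-methoxyphenyl)ethyl)phenoxy]-4-methoxyphenyl}-1,3-dioxolane | COc1cccc(CCc2ccc(cc2)Oc2cc(ccc2OC)C2OCCO2)c1Cl
F2 | step 7 | 2-[2-(1,3-dioxolan-2-yl)-4-methoxyphenyl]-4,4,5,5-tetramethyl-1,3,2-dioxaborolane | COc1ccc(B2OC(C)(C)C(C)(C)O2)c(c1)C1OCCO1
F3 | step 9 | 2-ethenyl-2'-{2-[4-(5-ethenyl-2-methoxyphenoxy)phenyl]ethyl}-4,6'-dimethoxybiphenyl | COc1cccc(CCc2ccc(cc2)Oc2cc(C=C)ccc2OC)c1-c1ccc(OC)cc1C=C
F0 | step 1 | none | none
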